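## Retrosynthetic overview

1. Manassantin B1 ⇐ Pd(0) deallylation of its ring-B 3-O-allyl ether ⇐ twofold Felkin–Anh reduction of a bis(α-aryloxy ketone) ⇐ double SN2 (inversion) of a bisphenol oxolane core with a lactate-derived (S)-α-tosyloxy ketone.
2. Bisphenol core ⇐ twofold sulfone-to-aryl substitution (arylzinc on an oxocarbenium ion, sets C2 and the 2,5-trans relationship), then fluoride, which releases two core molecules from one disiloxane tether.
3. Bis-sulfone ⇐ key step: twofold directed branched hydroformylation of a tethered bis-homoallylic alcohol; both γ-hydroxy aldehydes close to lactols in the same operation.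
4. Bis-homoallylic alcohol ⇐ twofold catalytic (Z)-crotylboration of a dialdehyde made from two vanillins and one TIPDS tether (the only phenol protecting group on that side).
5. Ring order: the only rings built are the two oxolanes, both closed together in step 3 (one per half of the tether); all arenes are bought.

Assumption: the anomeric carbons of 6 and 7 are epimer mixtures and are drawn without configuration; (S)-TRIP is taken as the catalyst enantiomer that crotylates the Si face of an aryl aldehyde (its antipode gives (R)-carbinols).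

## Route

Step 1
Reactants: 1 vanillin (4-hydroxy-3-methoxybenzaldehyde); 2 1,3-dichloro-1,1,3,3-tetraisopropyldisiloxane
Product: 3 1,3-bis(4-formyl-2-methoxyphenoxy)-1,1,3,3-tetraisopropyldisiloxane
Conditions: 1 (2.05 equiv), 2 (1.0 equiv), imidazole (4 equiv), DMF, 0 °C → rt
Reagents that add atoms: none
Why: O-silylation (silyl ether formation); one bifunctional disiloxane caps the phenols of two vanillins, so every later operation up to the core is twofold; no stereocentre.

Step 2
Reactants: 3 bis-aldehyde; 4 (Z)-crotylboronic acid pinacol ester (2-[(2Z)-but-2-en-1-yl]-4,4,5,5-tetramethyl-1,3,2-dioxaborolane)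
Product: 5 1,3-bis{4-[(1S,2R)-1-hydroxy-2-methylbut-3-en-1-yl]-2-methoxyphenoxy}-1,1,3,3-tetraisopropyldisiloxane
Conditions: 4 (2.4 equiv), (S)-TRIP phosphoric acid (10 mol%), 4 Å MS, toluene, −30 °C; aq NaHCO3 work-up
Reagents that add atoms: none
Why: Chiral-phosphoric-acid-catalysed crotylboration through a chair Zimmerman–Traxler transition state; the Z geometry gives the 1,2-syn relationship and the catalyst-bound boronate attacks the Si face of each aldehyde, setting (1S,2R) twice (future C5 and C4).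

Step 3
Reactants: 5 bis-homoallylic alcohol
Product: 7 1,3-bis{4-[(2S,3R,4R)-3,4-dimethyl-5-(phenylsulfonyl)oxolan-2-yl]-2-methoxyphenoxy}-1,1,3,3-tetraisopropyldisiloxane (C5 epimers), via bis-lactol 6 (not isolated)
Conditions: Rh(acac)(CO)2 (4 mol%), Ph2POMe (20 mol%), CO/H2 1:1 (40 bar), 4 Å MS, THF, 40 °C; vent, DBU (0.2 equiv), rt; then PhSO2H (3 equiv), CaCl2, CH2Cl2, rt
Reagents that add atoms: carbon monoxide, [C-]#[O+]; benzenesulfinic acid, O=S(O)c1ccccc1
Why: Directed branched hydroformylation with a catalytic phosphinite directing group (Ph2POMe exchanges onto each carbinol oxygen and a six-membered Rh chelate puts CHO on the internal vinyl carbon), after which each γ-hydroxy aldehyde closes to a lactol so that two oxolane rings form in this one operation; the new centre, α to the masked aldehyde, is equilibrated by DBU through the open form to the 3,4-trans lactol (methyl anti to the C4 methyl and the aryl group), and Ley-type exchange with PhSO2H gives the anomeric sulfones.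

Step 4
Reactants: 8 2-(allyloxy)phenol
Product: 9 2-(allyloxy)-4-bromophenol
Conditions: NBS (1.0 equiv), MeCN, 0 °C
Reagents that add atoms: N-bromosuccinimide, O=C1CCC(=O)N1Br
Why: Electrophilic aromatic bromination; the free OH is the stronger director, so bromine enters para to it (as with guaiacol), which fixes the ring-B oxygen pattern; no stereocentre.

Step 5
Reactants: 9 2-(allyloxy)-4-bromophenol
Product: 10 [2-(allyloxy)-4-bromophenoxy](tert-butyl)dimethylsilane
Conditions: TBSCl (1.2 equiv), imidazole (2 equiv), DMF, rt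
Reagents that add atoms: tert-butyldimethylsilyl chloride, C[Si](C)(Cl)C(C)(C)C
Why: O-silylation; masks the phenol for metalation and is later removed by the same fluoride that cuts the tether; no stereocentre.

Step 6
Reactants: 7 bis-sulfone; 10 silyl-protected aryl bromide
Product: 14 2-(allyloxy)-4-[(2S,3R,4R,5S)-5-(4-hydroxy-3-methoxyphenyl)-3,4-dimethyloxolan-2-yl]phenol (two molecules per molecule of 7), via arylmagnesium bromide 11 (not isolated), via arylzinc bromide 12 (not isolated), via tethered bis-oxolane 13 (not isolated)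
Conditions: 10 (2.6 equiv), Mg, LiCl, THF, rt; ZnBr2 (2.6 equiv), 0 °C → rt; add 7, THF, rt; aq NH4Cl; crude in THF, TBAF (4.5 equiv), AcOH (4.5 equiv), 0 °C
Reagents that add atoms: none
Why: Ley sulfone substitution: ZnBr2 ionises each anomeric sulfone to the oxocarbenium ion and the arylzinc adds anti to the C4 methyl and C5 aryl group (2,5-trans), giving the 2,3-cis-3,4-trans-4,5-cis oxolane with the new centre S; fluoride then cleaves both TBS ethers and the disiloxane, and minor stereoisomers are removed on the monomer.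

Step 7
Reactants: 15 4-bromo-1,2-dimethoxybenzene; 16 (2S)-2-hydroxy-N,N-dimethylpropanamide ((S)-N,N-dimethyllactamide)
Product: 18 (2S)-1-(3,4-dimethoxyphenyl)-2-hydroxypropan-1-one, via aryl Grignard 17 (not isolated)
Conditions: 15 (2.6 equiv), Mg, THF, reflux → rt; add 16 (1.0 equiv), THF, 0 °C → rt; aq NH4Cl
Reagents that add atoms: none
Why: Grignard acylation of a tertiary amide; the first equivalent makes the magnesium alkoxide, whose five-membered chelate holds the tetrahedral adduct until work-up, so no over-addition occurs and the lactate centre stays (S).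

Step 8
Reactants: 18 (S)-α-hydroxy ketone
Product: 19 (2S)-1-(3,4-dimethoxyphenyl)-1-oxopropan-2-yl 4-methylbenzenesulfonate
Conditions: TsCl (1.3 equiv), Et3N (1.5 equiv), DMAP (5 mol%), CH2Cl2, 0 °C
Reagents that add atoms: 4-toluenesulfonyl chloride, Cc1ccc(cc1)S(Cl)(=O)=O
Why: O-sulfonylation; the C–O bond is not broken, so (S) is retained.

Step 9
Reactants: 14 bisphenol core; 19 (S)-tosylate
Product: 20 (2R)-2-[2-(allyloxy)-4-[(2S,3R,4R,5S)-5-(4-{[(2R)-1-(3,4-dimethoxyphenyl)-1-oxopropan-2-yl]oxy}-3-methoxyphenyl)-3,4-dimethyloxolan-2-yl]phenoxy]-1-(3,4-dimethoxyphenyl)propan-1-one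
Conditions: 19 (2.4 equiv), Cs2CO3 (3 equiv), DMF, 0 °C → rt
Reagents that add atoms: none
Why: Double Williamson ether synthesis (SN2) at the α-keto carbon with inversion, (S)-tosylate to (R)-aryl ether at both C8; the tosylate leaving group is non-nucleophilic and cannot return, and the allylated 3-oxygen of ring B cannot compete.

Step 10
Reactants: 20 bis-ketone
Product: 21 (1R,2R)-2-[2-(allyloxy)-4-[(2S,3R,4R,5S)-5-(4-{[(1R,2R)-1-(3,4-dimethoxyphenyl)-1-hydroxypropan-2-yl]oxy}-3-methoxyphenyl)-3,4-dimethyloxolan-2-yl]phenoxy]-1-(3,4-dimethoxyphenyl)propan-1-ol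
Conditions: polymer-supported borohydride (BH4− on Amberlite IRA-400, 6 equiv), MeOH, 0 °C → rt
Reagents that add atoms: none
Why: Felkin–Anh (non-chelation) hydride reduction; with a non-coordinating ammonium counter-ion the aryloxy group lies anti to the incoming hydride, which gives the threo carbinol, (7R) next to (8R), at both side chains.

Step 11
Reactants: 21 3-O-allyl manassantin B1
Product: 22 manassantin B1
Conditions: Pd(PPh3)4 (5 mol%), morpholine (10 equiv), THF, rt
Reagents that add atoms: none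
Why: Tsuji–Trost deallylation; Pd(0) ionises the aryl allyl ether and morpholine traps the π-allyl, under neutral conditions that leave the benzylic alcohols, benzylic ethers and all eight stereocentres untouched.

## Compound list

1 | vanillin | COc1cc(C=O)ccc1O | starting material
2 | 1,3-dichloro-1,1,3,3-tetraisopropyldisiloxane | CC(C)[Si](Cl)(C(C)C)O[Si](Cl)(C(C)C)C(C)C | starting material
3 | 1,3-bis(4-formyl-2-methoxyphenoxy)-1,1,3,3-tetraisopropyldisiloxane | COc1cc(C=O)ccc1O[Si](C(C)C)(C(C)C)O[Si](C(C)C)(C(C)C)Oc1ccc(C=O)cc1OC | intermediate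
4 | (Z)-crotylboronic acid pinacol ester | C/C=C\CB1OC(C)(C)C(C)(C)O1 | starting material
5 | 1,3-bis{4-[(1S,2R)-1-hydroxy-2-methylbut-3-en-1-yl]-2-methoxyphenoxy}-1,1,3,3-tetraisopropyldisiloxane | COc1cc([C@@H](O)[C@H](C)C=C)ccc1O[Si](C(C)C)(C(C)C)O[Si](C(C)C)(C(C)C)Oc1ccc([C@@H](O)[C@H](C)C=C)cc1OC | intermediate
6 | 1,3-bis{4-[(2S,3R,4R)-5-hydroxy-3,4-dimethyloxolan-2-yl]-2-methoxyphenoxy}-1,1,3,3-tetraisopropyldisiloxane (bis-lactol, anomers, not isolated) | COc1cc([C@H]2OC(O)[C@H](C)[C@H]2C)ccc1O[Si](C(C)C)(C(C)C)O[Si](C(C)C)(C(C)C)Oc1ccc([C@H]2OC(O)[C@H](C)[C@H]2C)cc1OC | intermediate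
7 | 1,3-bis{4-[(2S,3R,4R)-3,4-dimethyl-5-(phenylsulfonyl)oxolan-2-yl]-2-methoxyphenoxy}-1,1,3,3-tetraisopropyldisiloxane (C5 epimers) | COc1cc([C@H]2OC(S(=O)(=O)c3ccccc3)[C@H](C)[C@H]2C)ccc1O[Si](C(C)C)(C(C)C)O[Si](C(C)C)(C(C)C)Oc1ccc([C@H]2OC(S(=O)(=O)c3ccccc3)[C@H](C)[C@H]2C)cc1OC | intermediate
8 | 2-(allyloxy)phenol | C=CCOc1ccccc1O | starting material
9 | 2-(allyloxy)-4-bromophenol | C=CCOc1cc(Br)ccc1O | intermediate
10 | [2-(allyloxy)-4-bromophenoxy](tert-butyl)dimethylsilane | C=CCOc1cc(Br)ccc1O[Si](C)(C)C(C)(C)C | intermediate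
11 | {3-(allyloxy)-4-[(tert-butyldimethylsilyl)oxy]phenyl}magnesium bromide (not isolated) | C=CCOc1cc([Mg]Br)ccc1O[Si](C)(C)C(C)(C)C | intermediate
12 | {3-(allyloxy)-4-[(tert-butyldimethylsilyl)oxy]phenyl}zinc bromide (not isolated) | C=CCOc1cc([Zn]Br)ccc1O[Si](C)(C)C(C)(C)C | intermediate
13 | 1,3-bis{4-[(2S,3R,4R,5S)-5-{3-(allyloxy)-4-[(tert-butyldimethylsilyl)oxy]phenyl}-3,4-dimethyloxolan-2-yl]-2-methoxyphenoxy}-1,1,3,3-tetraisopropyldisiloxane (not isolated) | COc1cc([C@H]2O[C@H](c3ccc(O[Si](C)(C)C(C)(C)C)c(OCC=C)c3)[C@H](C)[C@H]2C)ccc1O[Si](C(C)C)(C(C)C)O[Si](C(C)C)(C(C)C)Oc1ccc([C@H]2O[C@H](c3ccc(O[Si](C)(C)C(C)(C)C)c(OCC=C)c3)[C@H](C)[C@H]2C)cc1OC | intermediate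
14 | 2-(allyloxy)-4-[(2S,3R,4R,5S)-5-(4-hydroxy-3-methoxyphenyl)-3,4-dimethyloxolan-2-yl]phenol | COc1cc([C@H]2O[C@H](c3ccc(O)c(OCC=C)c3)[C@H](C)[C@H]2C)ccc1O | intermediate
15 | 4-bromo-1,2-dimethoxybenzene | COc1ccc(Br)cc1OC | starting material
16 | (2S)-2-hydroxy-N,N-dimethylpropanamide | C[C@H](O)C(=O)N(C)C | starting material
17 | (3,4-dimethoxyphenyl)magnesium bromide (not isolated) | COc1ccc([Mg]Br)cc1OC | intermediate
18 | (2S)-1-(3,4-dimethoxyphenyl)-2-hydroxypropan-1-one | C[C@H](O)C(=O)c1ccc(OC)c(OC)c1 | intermediate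
19 | (2S)-1-(3,4-dimethoxyphenyl)-1-oxopropan-2-yl 4-methylbenzenesulfonate | C[C@H](OS(=O)(=O)c1ccc(C)cc1)C(=O)c1ccc(OC)c(OC)c1 | intermediate
20 | bis-ketone: core 14 carrying a (2R)-1-(3,4-dimethoxyphenyl)-1-oxopropan-2-yl group on each para oxygen | COc1ccc(C(=O)[C@@H](C)Oc2ccc([C@H]3O[C@H](c4ccc(O[C@H](C)C(=O)c5ccc(OC)c(OC)c5)c(OC)c4)[C@H](C)[C@H]3C)cc2OCC=C)cc1OC | intermediate
21 | 3-O-allyl manassantin B1 (both side chains 7R,8R) | COc1ccc([C@@H](O)[C@@H](C)Oc2ccc([C@H]3O[C@H](c4ccc(O[C@H](C)[C@H](O)c5ccc(OC)c(OC)c5)c(OC)c4)[C@H](C)[C@H]3C)cc2OCC=C)cc1OC | intermediate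
22 | manassantin B1 | COc1ccc([C@@H](O)[C@@H](C)Oc2ccc([C@H]3O[C@H](c4ccc(O[C@H](C)[C@H](O)c5ccc(OC)c(OC)c5)c(OC)c4)[C@H](C)[C@H]3C)cc2O)cc1OC | target

## Step count and risks

Total steps: 11. Longest linear sequence: 7 (steps 1, 2, 3, 6, 9, 10, 11, from vanillin).

Steps most likely to fail:

Step 3 (twofold directed hydroformylation; risk of linear aldehyde, incomplete conversion, or poor control of the new methyl-bearing centre). The fallback sets out from 5 and installs the extra carbon by a classical sequence. Twofold 9-BBN hydroboration with NaBO3 oxidation gives the bis(1,4-diol) F1. TEMPO/PhI(OAc)2 oxidises each primary alcohol and closes it onto the benzylic one, giving the bis(cis-4-methyl-5-aryl lactone) F2. LDA/MeI at −78 °C methylates each lactone anti to the C4 methyl, giving the bis(3R,4R,5S) lactone F3. DIBAL-H at −78 °C reduces it to bis-lactol 6, where the route is rejoined (6 is sulfonylated to 7 as in step 3).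

Step 6 (twofold arylzinc substitution; risk of low facial selectivity or C5 epimerisation under ZnBr2).

Step 9 (double SN2 at an enolisable secondary α-keto tosylate; risk of C8 erosion or elimination under carbonate). The fallback sets out from 14 and the hydroxy ketone 18 and forms both aryl ethers by a double Mitsunobu reaction (PPh3, DIAD, toluene, 0 °C). This inverts the (S)-carbinol under near-neutral conditions and arrives directly at 20; step 8 falls away and no new compound is made (F0).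

Further compounds

F1 | step 3 | 1,3-bis{4-[(1S,2R)-1,4-dihydroxy-2-methylbutyl]-2-methoxyphenoxy}-1,1,3,3-tetraisopropyldisiloxane | COc1cc([C@@H](O)[C@H](C)CCO)ccc1O[Si](C(C)C)(C(C)C)O[Si](C(C)C)(C(C)C)Oc1ccc([C@@H](O)[C@H](C)CCO)cc1OC
F2 | step 3 | 1,3-bis{4-[(2S,3R)-3-methyl-5-oxooxolan-2-yl]-2-methoxyphenoxy}-1,1,3,3-tetraisopropyldisiloxane | COc1cc([C@H]2OC(=O)C[C@H]2C)ccc1O[Si](C(C)C)(C(C)C)O[Si](C(C)C)(C(C)C)Oc1ccc([C@H]2OC(=O)C[C@H]2C)cc1OC
F3 | step 3 | 1,3-bis{4-[(2S,3R,4R)-3,4-dimethyl-5-oxooxolan-2-yl]-2-methoxyphenoxy}-1,1,3,3-tetraisopropyldisiloxane | COc1cc([C@H]2OC(=O)[C@H](C)[C@H]2C)ccc1O[Si](C(C)C)(C(C)C)O[Si](C(C)C)(C(C)C)Oc1ccc([C@H]2OC(=O)[C@H](C)[C@H]2C)cc1OC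
F0 | step 9 | none | none
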